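The data come from a simulation from invented constants, and the scatter is random.

The rate of making Q at the mark of 5.0% conversion cannot be read off the earlier runs: their earliest reading, 1.33 h in ochre, finds 51.3% of J already gone.

| flask | J | L | G | Z | remark |
|---|---|---|---|---|---|
| blue | 0.80 M | 0.96 M | 0.040 M | 5.9 mM | run made earlier |
| ochre | 0.80 M | 0.96 M | 0.040 M | 13 mM | run made earlier |
| teal | 0.80 M | 0.96 M | 0.060 M | 8.8 mM | run made earlier |
| flask | 0.80 M | 0.960 M | 0.0400 M | 8.8 mM |  |

- blue (time / h: Q / %, J / %): 2.50: 25.6, 52.1; 5.00: 47.6, 33.1; 8.00: 68.5, 16.2; 10.0: 78.1, 10.4; 12.0: 83.9, 7.0; 15.0: 92.4, 2.5; 20.0: 94.9, 0.5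
- ochre (time / h: Q / %, J / %): 1.33: 29.5, 48.7; 2.00: 42.6, 36.8; 3.00: 60.1, 25.6; 5.00: 80.2, 9.8; 8.00: 92.4, 2.3; 12.0: 94.9, 0.5; 20.0: 95.2, 0
- teal (time / h: Q / %, J / %): 4.00: 56.7, 27.1; 8.00: 83.1, 7.5; 10.0: 86.8, 2.6; 15.0: 92.9, 1.3; 20.0: 92.8, 0

(standard deviation of a reading: 1 percentage point)

1. factor on the rate of making Q when 5.0% of the J are converted if L is charged twice over
2. factor on the rate when 5.0% of the J are converted if Z is charged at 40 mM instead

- the analysis behind the earlier runs scatters by 1 percentage point, standard deviation
- steps that have been proposed: J + Z -> Z + X; Z + X <-> D; L + D -> Z + Q; J + G -> E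
- no earlier run changes the charge of L; that part of a forecast is a guess

Two chemists argue at the board about doubling L. The first says that Q comes from L + D, so the rate is a constant times cL times cD. With cD unchanged, twice the cL gives twice the rate. The second replies that cD does not stay unchanged, since more L also clears D faster. Once D is used as fast as it is made, the rate equals the feed of D, and cL drops out, which gives a factor of 1.

Their quarrel is about time, so I reckon the time from ochre. Between 1.33 h and 2.00 h Q rises by 13 percentage points, a rate of 0.156 M h⁻¹, while cL stands near 0.672 M. The catalyst in D cannot exceed the 13 mM charged, so these readings give a lower limit on the constant. At the charged cL, a D therefore lives at most 3.49 min. This is the clearing time, the time in which L turns D into Z and Q, with D reacting in a pseudo-first-order way at fixed cL.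

A look made early against this time belongs to the first chemist, and a look made late against it belongs to the second. The readings do not give the time of the mark, so I commit only to a factor between 1 and 2. Clearing at fixed cL does not contain cZ, so I give no reckoning for the second question.

The forecast takes the first side, with 1.9 for doubled L and 7 for Z at 40 mM: “Doubling L should nearly double the rate.”

The flask gives 1.59 for doubled L, between the two views, and 5.27 for Z at 40 mM.

    J + Z → Z + X (k = 0.0174 L mol⁻¹ s⁻¹)
    Z + X ⇌ D (K = 82.4 L mol⁻¹, k = 0.0666 L mol⁻¹ s⁻¹)
    L + D → Z + Q (k = 0.0115 L mol⁻¹ s⁻¹)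
    J + G → E (k = 0.0240 L mol⁻¹ s⁻¹)

The mark is reached after 1.31 min, which is 0.375 of the clearing time read from ochre, and since that time is an upper limit, this share is a lower one. At 2.09 h, which by that same upper limit is at least 35.9 clearing times into this flask, D is made 1.00 times as fast as it is used up.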